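Numbering runs from carboxyl C1 along the chain to benzylic C14. Everything rests on cutting C8–C9, between the methyl-bearing stereocentre C8 and the allylic CH2 beside the C10–C13 diene. C8 is homoallylic to C10=C11, an Ireland–Claisen retron once the C8 methyl (C8') is read as a carboxyl. The finished 1,2-dioxane (O1, O2, C3–C6) and the phenyl-terminated chain are therefore tethered as an enoate, the C8' ester of a bis-allylic C11 carbinol. Copper hydride turns C7=C8–C8'O2R into a silyl ketene acetal without base, sparing the β-peroxy ester; the [3,3] shift then forms C8–C9, sets C8, draws the E,E-diene and cuts the C11–O tether in one operation.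

Key step: step 13

Remark on the chemistry: O1 is the ring oxygen on C6 and O2 that on C3; the hydrosilylation of step 13 is assumed to give the E silyl ketene acetal (C7 trans to OSi), and the configuration of the C11 carbinol is chosen for that geometry.

**Dioxane fragment**

Step 1
Reactants: 1 but-2-yn-1-ol
Product: 3 (Z)-3-iodobut-2-en-1-ol, via cyclic alkenylalanate 2 (not isolated)
Conditions: NaAlH2(OCH2CH2OMe)2 (Red-Al), THF, 0 °C → rt; then I2, THF, −78 °C → 0 °C
Reagents that add atoms: iodine, II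
Why: Hydroxyl-directed trans-hydroalumination of the propargylic alcohol puts aluminium on the methyl-bearing carbon, and iodinolysis with retention gives the Z iodide (hydroalumination–iodination).

Step 2
Reactants: 4 methyl (2R)-3-bromo-2-methylpropanoate; 3 (Z)-3-iodobut-2-en-1-ol
Product: 6 methyl (2S,4Z)-6-hydroxy-2,4-dimethylhex-4-enoate, via alkylzinc bromide 5 (not isolated)
Conditions: Zn dust, LiCl, THF, 50 °C; then 3, Pd(OAc)2 (cat.), SPhos (cat.), THF, 25 °C
Reagents that add atoms: none
Why: The Negishi coupling keeps the Z geometry of the alkenyl iodide, tolerates the free hydroxyl, and leaves untouched the C4 stereocentre, which comes from the chiral pool.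

Step 3
Reactants: 6 methyl (2S,4Z)-6-hydroxy-2,4-dimethylhex-4-enoate; 7 trimethyl phosphonoacetate
Product: 9 methyl (2E,4S,6Z)-8-hydroxy-4,6-dimethylocta-2,6-dienoate, via hydroxy aldehyde 8 (not isolated)
Conditions: iBu2AlH (2.1 equiv), CH2Cl2, −78 °C; then 7/NaH in THF, −78 °C → rt; aq. Rochelle salt
Reagents that add atoms: none
Why: Partial ester reduction to the aluminium hemiacetal followed by Horner–Wadsworth–Emmons olefination in the same flask gives the E enoate and avoids handling the epimerisable α-methyl aldehyde.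

Step 4
Reactants: 9 methyl (2E,4S,6Z)-8-hydroxy-4,6-dimethylocta-2,6-dienoate
Product: 10 methyl (2E,4S)-5-[(2R,3S)-3-(hydroxymethyl)-2-methyloxiran-2-yl]-4-methylpent-2-enoate
Conditions: Ti(OiPr)4 (cat.), L-(+)-diethyl tartrate (cat.), t-BuOOH, 4 Å MS, CH2Cl2, −20 °C
Reagents that add atoms: tert-butyl hydroperoxide, CC(C)(C)OO
Why: In this Sharpless asymmetric epoxidation, L-(+)-tartrate epoxidises the Z-trisubstituted (nerol-type) allylic alcohol under reagent control on the face that makes C6 R and C7 S, while the electron-poor enoate is inert.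

Step 5
Reactants: 10 methyl (2E,4S)-5-[(2R,3S)-3-(hydroxymethyl)-2-methyloxiran-2-yl]-4-methylpent-2-enoate
Product: 11 methyl (2E,4S,6S,7S)-6-hydroperoxy-7,8-dihydroxy-4,6-dimethyloct-2-enoate
Conditions: H2O2 (anhydrous ethereal solution, excess), H3PMo12O40 (cat.), Et2O, rt
Reagents that add atoms: hydrogen peroxide, OO
Why: In this acid-catalysed epoxide perhydrolysis, H2O2 attacks the tertiary, cation-stabilising C6 anti to the leaving oxygen, so inversion turns 6R into the required 6S tertiary hydroperoxide.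

Step 6
Reactants: 11 methyl (2E,4S,6S,7S)-6-hydroperoxy-7,8-dihydroxy-4,6-dimethyloct-2-enoate
Product: 12 methyl 2-[(3R,4S,6S)-6-[(1S)-1,2-dihydroxyethyl]-4,6-dimethyl-1,2-dioxan-3-yl]acetate
Conditions: Et2NH (cat.), CF3CH2OH, rt
Reagents that add atoms: none
Why: The hydroperoxide, far more acidic and nucleophilic than the two hydroxyls, adds 6-exo-trig (intramolecular oxa-Michael) through a chair with the C4 methyl, the C6 dihydroxyethyl arm and the forming C3 acetate arm all equatorial, which sets 3R (3,4-trans) and is also the thermodynamic outcome of this reversible addition.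

Step 7
Reactants: 12 methyl 2-[(3R,4S,6S)-6-[(1S)-1,2-dihydroxyethyl]-4,6-dimethyl-1,2-dioxan-3-yl]acetate
Product: 13 methyl 2-[(3R,4S,6S)-6-formyl-4,6-dimethyl-1,2-dioxan-3-yl]acetate
Conditions: NaIO4 on silica gel, CH2Cl2, rt
Reagents that add atoms: none
Why: Malaprade glycol cleavage removes the terminal CH2OH carbon as formaldehyde and leaves C7 as a non-enolisable α-peroxy aldehyde, dialkyl peroxides being inert to periodate.

**Phenyl-terminated fragment**

Step 8
Reactants: 14 phenylacetaldehyde; 15 2-(triphenylphosphoranylidene)propanal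
Product: 16 (2E)-2-methyl-4-phenylbut-2-enal
Conditions: toluene, 90 °C
Reagents that add atoms: none
Why: Wittig olefination with the stabilised formyl ylide gives the E trisubstituted enal, which fixes the C12=C13 geometry.

Step 9
Reactants: 16 (2E)-2-methyl-4-phenylbut-2-enal; 17 isopropenylmagnesium bromide
Product: 18 rac-(4E)-2,4-dimethyl-6-phenylhexa-1,4-dien-3-ol
Conditions: THF, −78 °C → 0 °C; then aq. NH4Cl
Reagents that add atoms: none
Why: 1,2-Addition of the alkenyl Grignard reagent to the enal gives the racemic bis-allylic alcohol.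

Step 10
Reactants: 18 rac-(4E)-2,4-dimethyl-6-phenylhexa-1,4-dien-3-ol
Product: 19 (3S,4E)-2,4-dimethyl-6-phenylhexa-1,4-dien-3-ol
Conditions: Ti(OiPr)4 (cat.), D-(−)-diisopropyl tartrate (cat.), t-BuOOH (0.6 equiv), 4 Å MS, CH2Cl2, −20 °C
Reagents that add atoms: none
Why: In this Sharpless kinetic resolution with D-(−)-tartrate, the R enantiomer is epoxidised quickly at its electron-rich trisubstituted alkene, whereas the S enantiomer, whose only matched alkene is the much less nucleophilic isopropenyl group, is recovered.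

Step 11
Reactants: 19 (3S,4E)-2,4-dimethyl-6-phenylhexa-1,4-dien-3-ol; 20 diethylphosphonoacetic acid
Product: 21 (3S,4E)-2,4-dimethyl-6-phenylhexa-1,4-dien-3-yl 2-(diethoxyphosphoryl)acetate
Conditions: DCC, DMAP (cat.), CH2Cl2, 0 °C → rt
Reagents that add atoms: none
Why: Steglich esterification acylates the oxygen under neutral conditions, so the bis-allylic carbinol does not ionise and C11 keeps its configuration.

**Union and endgame**

Step 12
Reactants: 13 methyl 2-[(3R,4S,6S)-6-formyl-4,6-dimethyl-1,2-dioxan-3-yl]acetate; 21 (3S,4E)-2,4-dimethyl-6-phenylhexa-1,4-dien-3-yl 2-(diethoxyphosphoryl)acetate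
Product: 22 (3S,4E)-2,4-dimethyl-6-phenylhexa-1,4-dien-3-yl (2E)-3-[(3S,5S,6R)-6-(2-methoxy-2-oxoethyl)-3,5-dimethyl-1,2-dioxan-3-yl]prop-2-enoate
Conditions: LiCl, iPr2NEt, MeCN, 0 °C → rt
Reagents that add atoms: none
Why: Horner–Wadsworth–Emmons olefination under Masamune–Roush conditions gives the E enoate with a base too weak to harm the β-peroxy ester, and olefination of α-peroxy aldehydes is a known operation.

Step 13
Reactants: 22 (3S,4E)-2,4-dimethyl-6-phenylhexa-1,4-dien-3-yl (2E)-3-[(3S,5S,6R)-6-(2-methoxy-2-oxoethyl)-3,5-dimethyl-1,2-dioxan-3-yl]prop-2-enoate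
Product: 25 (2R,4E,6E)-2-{[(3S,5S,6R)-6-(2-methoxy-2-oxoethyl)-3,5-dimethyl-1,2-dioxan-3-yl]methyl}-4,6-dimethyl-8-phenylocta-4,6-dienoic acid, via E silyl ketene acetal 23 (not isolated), via silyl ester 24 (not isolated)
Conditions: Cu(OAc)2 (5 mol %), 1,2-bis(diphenylphosphino)benzene (5 mol %), (EtO)2MeSiH (2 equiv), toluene, 0 °C → rt; then aq. citric acid, THF
Reagents that add atoms: none
Why: The phosphine-ligated copper hydride formed from Cu(OAc)2 and the silane delivers hydride to C7 of the polarised enoate, and exchange of the copper enolate with the silane releases silyl ketene acetal 23, so the C8 nucleophile arises regiospecifically without base and the enolisable, elimination-prone β-peroxy ester C1–C3 is never deprotonated. 23 then rearranges through the six-membered chair C8=C8'–O–C11–C10=C9, making C8–C9 while the C11–O tether breaks, the closest known reaction type being the copper hydride (or rhodium hydride) catalysed reductive Ireland–Claisen rearrangement of allylic α,β-unsaturated esters. No ring is closed, the only cycle being the transition state. C8 is controlled by C11: the E ketene acetal is expected because in the cyclic copper-to-silicon exchange the neopentyl-like C7 arm lies anti to the oxygen being silylated, and with the C12 alkenyl group of the 11S carbinol equatorial the chair joins the faces that give 8R, the stereocentre C11 being consumed as C10=C11 emerges E. The step needs site selectivity between the two allyl termini, secured because the unsubstituted C9H2 is far less hindered than C13 and only its path gives the conjugated, twice trisubstituted diene. It also needs chemoselectivity, secured because copper hydride attacks only the electron-poor C7=C8 and should leave the isolated alkenes, the methyl ester and the dialkyl peroxide alone at or below room temperature.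

Step 14
Reactants: 25 (2R,4E,6E)-2-{[(3S,5S,6R)-6-(2-methoxy-2-oxoethyl)-3,5-dimethyl-1,2-dioxan-3-yl]methyl}-4,6-dimethyl-8-phenylocta-4,6-dienoic acid
Product: 27 methyl 2-[(3R,4S,6R)-6-[(2R,4E,6E)-2-(hydroxymethyl)-4,6-dimethyl-8-phenylocta-4,6-dien-1-yl]-4,6-dimethyl-1,2-dioxan-3-yl]acetate, via mixed anhydride 26 (not isolated)
Conditions: iBuOCOCl, N-methylmorpholine, THF, −15 °C; then NaBH4, H2O, 0 °C
Reagents that add atoms: none
Why: Mixed carbonic anhydride activation followed by NaBH4 reduction converts only the free C8' acid and leaves the methyl ester, the diene and the dialkyl peroxide untouched.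

Step 15
Reactants: 27 methyl 2-[(3R,4S,6R)-6-[(2R,4E,6E)-2-(hydroxymethyl)-4,6-dimethyl-8-phenylocta-4,6-dien-1-yl]-4,6-dimethyl-1,2-dioxan-3-yl]acetate
Product: 28 methyl 2-[(3R,4S,6S)-6-[(2R,4E,6E)-2-(iodomethyl)-4,6-dimethyl-8-phenylocta-4,6-dien-1-yl]-4,6-dimethyl-1,2-dioxan-3-yl]acetate
Conditions: PPh3, I2, imidazole, CH2Cl2, 0 °C (premixed); then 27
Reagents that add atoms: iodine, II
Why: In this Appel-type iodination the phosphine is consumed by iodine before the substrate is added, so the peroxide never meets free PPh3, and C8 is not involved (the change of the C6 descriptor is only a change of priorities).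

Step 16
Reactants: 28 methyl 2-[(3R,4S,6S)-6-[(2R,4E,6E)-2-(iodomethyl)-4,6-dimethyl-8-phenylocta-4,6-dien-1-yl]-4,6-dimethyl-1,2-dioxan-3-yl]acetate
Product: 29 methyl 2-[(3R,4S,6R)-4,6-dimethyl-6-[(2R,4E,6E)-2,4,6-trimethyl-8-phenylocta-4,6-dien-1-yl]-1,2-dioxan-3-yl]acetate
Conditions: NaBH4, DMSO, rt
Reagents that add atoms: none
Why: SN2 displacement of the primary iodide by borohydride in a dipolar aprotic solvent turns C8' into the C8 methyl group without radicals, which could attack the O–O bond.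

Step 17
Reactants: 29 methyl 2-[(3R,4S,6R)-4,6-dimethyl-6-[(2R,4E,6E)-2,4,6-trimethyl-8-phenylocta-4,6-dien-1-yl]-1,2-dioxan-3-yl]acetate
Product: 30 2-[(3R,4S,6R)-4,6-dimethyl-6-[(2R,4E,6E)-2,4,6-trimethyl-8-phenylocta-4,6-dien-1-yl]-1,2-dioxan-3-yl]acetic acid (CNP0330752.2)
Conditions: LiOH, THF/H2O, 0 °C → rt; then 1 M HCl to pH 3
Reagents that add atoms: lithium hydroxide, [Li+].[OH-]
Why: Saponification of the unhindered methyl ester should be clean, since any retro-oxa-Michael opening is reversible and recloses to the all-equatorial dioxane.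

**Compound list**

1 | but-2-yn-1-ol | CC#CCO | starting material
2 | cyclic sodium alkenylalanate (five-membered O–Al–C chelate from 1) | CC1=CCO[Al-]1(OCCOC)OCCOC.[Na+] | intermediate
3 | (Z)-3-iodobut-2-en-1-ol | C/C(I)=C/CO | intermediate
4 | methyl (2R)-3-bromo-2-methylpropanoate | COC(=O)[C@@H](C)CBr | starting material
5 | [(2R)-3-methoxy-2-methyl-3-oxopropyl]zinc bromide | COC(=O)[C@@H](C)C[Zn]Br | intermediate
6 | methyl (2S,4Z)-6-hydroxy-2,4-dimethylhex-4-enoate | COC(=O)[C@@H](C)C/C(C)=C\CO | intermediate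
7 | trimethyl phosphonoacetate | COC(=O)CP(=O)(OC)OC | starting material
8 | (2S,4Z)-6-hydroxy-2,4-dimethylhex-4-enal (present as its aluminium alkoxide) | O=C[C@@H](C)C/C(C)=C\CO | intermediate
9 | methyl (2E,4S,6Z)-8-hydroxy-4,6-dimethylocta-2,6-dienoate | COC(=O)/C=C/[C@@H](C)C/C(C)=C\CO | intermediate
10 | methyl (2E,4S)-5-[(2R,3S)-3-(hydroxymethyl)-2-methyloxiran-2-yl]-4-methylpent-2-enoate | COC(=O)/C=C/[C@@H](C)C[C@@]1(C)O[C@H]1CO | intermediate
11 | methyl (2E,4S,6S,7S)-6-hydroperoxy-7,8-dihydroxy-4,6-dimethyloct-2-enoate | COC(=O)/C=C/[C@@H](C)C[C@](C)(OO)[C@@H](O)CO | intermediate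
12 | methyl 2-[(3R,4S,6S)-6-[(1S)-1,2-dihydroxyethyl]-4,6-dimethyl-1,2-dioxan-3-yl]acetate | OC[C@H](O)[C@]1(C)C[C@H](C)[C@@H](CC(=O)OC)OO1 | intermediate
13 | methyl 2-[(3R,4S,6S)-6-formyl-4,6-dimethyl-1,2-dioxan-3-yl]acetate | O=C[C@]1(C)C[C@H](C)[C@@H](CC(=O)OC)OO1 | intermediate
14 | phenylacetaldehyde | O=CCc1ccccc1 | starting material
15 | 2-(triphenylphosphoranylidene)propanal | CC(C=O)=P(c1ccccc1)(c1ccccc1)c1ccccc1 | starting material
16 | (2E)-2-methyl-4-phenylbut-2-enal | O=C/C(C)=C/Cc1ccccc1 | intermediate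
17 | isopropenylmagnesium bromide | C=C(C)[Mg]Br | starting material
18 | rac-(4E)-2,4-dimethyl-6-phenylhexa-1,4-dien-3-ol | C=C(C)C(O)/C(C)=C/Cc1ccccc1 | intermediate
19 | (3S,4E)-2,4-dimethyl-6-phenylhexa-1,4-dien-3-ol | C=C(C)[C@H](O)/C(C)=C/Cc1ccccc1 | intermediate
20 | diethylphosphonoacetic acid | CCOP(=O)(CC(=O)O)OCC | starting material
21 | (3S,4E)-2,4-dimethyl-6-phenylhexa-1,4-dien-3-yl 2-(diethoxyphosphoryl)acetate | CCOP(=O)(OCC)CC(=O)O[C@@H](C(C)=C)/C(C)=C/Cc1ccccc1 | intermediate
22 | (3S,4E)-2,4-dimethyl-6-phenylhexa-1,4-dien-3-yl (2E)-3-[(3S,5S,6R)-6-(2-methoxy-2-oxoethyl)-3,5-dimethyl-1,2-dioxan-3-yl]prop-2-enoate | O=C(/C=C/[C@]1(C)C[C@H](C)[C@@H](CC(=O)OC)OO1)O[C@@H](C(C)=C)/C(C)=C/Cc1ccccc1 | intermediate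
23 | E diethoxy(methyl)silyl ketene acetal of the C7,C8-saturated ester (C7 trans to OSi, 11S, ring as in 13) | CCO[Si](C)(OCC)O/C(O[C@@H](C(C)=C)/C(C)=C/Cc1ccccc1)=C/C[C@]1(C)C[C@H](C)[C@@H](CC(=O)OC)OO1 | intermediate
24 | diethoxy(methyl)silyl ester of acid 25 | CC(=C\Cc1ccccc1)/C=C(\C)C[C@@H](C(=O)O[Si](C)(OCC)OCC)C[C@]1(C)C[C@H](C)[C@@H](CC(=O)OC)OO1 | intermediate
25 | (2R,4E,6E)-2-{[(3S,5S,6R)-6-(2-methoxy-2-oxoethyl)-3,5-dimethyl-1,2-dioxan-3-yl]methyl}-4,6-dimethyl-8-phenylocta-4,6-dienoic acid | CC(=C\Cc1ccccc1)/C=C(\C)C[C@@H](C(=O)O)C[C@]1(C)C[C@H](C)[C@@H](CC(=O)OC)OO1 | intermediate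
26 | isobutyl carbonic anhydride of acid 25 | CC(=C\Cc1ccccc1)/C=C(\C)C[C@@H](C(=O)OC(=O)OCC(C)C)C[C@]1(C)C[C@H](C)[C@@H](CC(=O)OC)OO1 | intermediate
27 | methyl 2-[(3R,4S,6R)-6-[(2R,4E,6E)-2-(hydroxymethyl)-4,6-dimethyl-8-phenylocta-4,6-dien-1-yl]-4,6-dimethyl-1,2-dioxan-3-yl]acetate | CC(=C\Cc1ccccc1)/C=C(\C)C[C@@H](CO)C[C@]1(C)C[C@H](C)[C@@H](CC(=O)OC)OO1 | intermediate
28 | methyl 2-[(3R,4S,6S)-6-[(2R,4E,6E)-2-(iodomethyl)-4,6-dimethyl-8-phenylocta-4,6-dien-1-yl]-4,6-dimethyl-1,2-dioxan-3-yl]acetate | CC(=C\Cc1ccccc1)/C=C(\C)C[C@@H](CI)C[C@]1(C)C[C@H](C)[C@@H](CC(=O)OC)OO1 | intermediate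
29 | methyl 2-[(3R,4S,6R)-4,6-dimethyl-6-[(2R,4E,6E)-2,4,6-trimethyl-8-phenylocta-4,6-dien-1-yl]-1,2-dioxan-3-yl]acetate | CC(=C\Cc1ccccc1)/C=C(\C)C[C@@H](C)C[C@]1(C)C[C@H](C)[C@@H](CC(=O)OC)OO1 | intermediate
30 | 2-[(3R,4S,6R)-4,6-dimethyl-6-[(2R,4E,6E)-2,4,6-trimethyl-8-phenylocta-4,6-dien-1-yl]-1,2-dioxan-3-yl]acetic acid | CC(=C\Cc1ccccc1)/C=C(\C)C[C@@H](C)C[C@]1(C)C[C@H](C)[C@@H](CC(=O)O)OO1 | target

**Step count**

- Total step count: 17.
- Longest linear sequence: 13 steps (steps 1–7, then 12–17).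

**Steps most likely to fail**

Step 13.
- What may go wrong: a mixed ketene acetal geometry, or leakage through a boat transition state, would erode the transfer of chirality from C11 to C8. Electron transfer from the copper hydride system to the O–O bond would open the ring.
- Fallback: the same C8–C9 bond is formed by an intermolecular Evans alkylation. It sets out from 13 and 16 and comes back at 27.
- Aldehyde 13 is olefinated (LiCl, iPr2NEt) with (4R)-4-benzyl-3-[(diethoxyphosphoryl)acetyl]-1,3-oxazolidin-2-one to the E enimide F1. Diimide (2-nitrobenzenesulfonylhydrazide, Et3N) then saturates C7=C8 to the imide F2.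
- Enal 16 is extended with Ph3P=C(CH3)CO2Et to ethyl (2E,4E)-2,4-dimethyl-6-phenylhexa-2,4-dienoate F3, reduced with iBu2AlH to the dienol F4, and converted with CBr4/PPh3 into the dienyl bromide F5.
- NaN(SiMe3)2 at −78 °C deprotonates only the imide of F2, which is far more acidic than the methyl ester. The chelated Z enolate is alkylated by F5 on the face away from the benzyl group to give the 8R imide F6.
- NaBH4 in THF/H2O then removes the auxiliary reductively and gives 27.

Step 5.
- What may go wrong: partial ionisation at C6 before the peroxide arrives would scramble the new tertiary centre. Attack at C7 or acid-induced rearrangement of the epoxide would consume material.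
- Fallback: the C6–O bond is installed by radical hydroperoxysilylation in place of ionic ring opening. This gives up control at C6 and relies on separation. It sets out from 5 and comes back at 13.
- Negishi coupling of 5 with 2-bromoprop-2-en-1-ol gives methyl (2S)-4-(hydroxymethyl)-2-methylpent-4-enoate F7. The reduction–olefination of step 3 then gives methyl (2E,4S)-6-(hydroxymethyl)-4-methylhepta-2,6-dienoate F8.
- Mukaiyama–Isayama peroxidation (Co(thd)2, O2, Et3SiH) adds hydrogen to the terminal CH2, which becomes the C6 methyl, and the silylperoxy group to C6. This gives the triethylsilyl peroxide F9 as both C6 epimers.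
- Desilylation (HCl, MeOH) and Et2NH in CF3CH2OH close the ring, chromatography isolates the hydroxymethyl dioxane F10, and Dess–Martin periodinane oxidises it to 13.

Step 16.
- What may go wrong: hydride displacement at the β-branched primary carbon may be slow, so base-induced opening of the β-peroxy ester or reduction of the methyl ester competes.
- Fallback: the oxygen is removed through a diazene instead of an SN2 step. It sets out from 27 and comes back at 29.
- Dess–Martin oxidation of 27 gives the aldehyde F11, and condensation with TsNHNH2 gives the tosylhydrazone F12.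
- Reduction with catecholborane followed by NaOAc·3H2O (Caglioti-type deoxygenation) expels sulfinate and nitrogen and leaves the C8 methyl group of 29.

Further compounds
F1 | step 13 | E enimide: (4R)-4-benzyl-3-[(2E)-3-(dioxanyl)prop-2-enoyl]-1,3-oxazolidin-2-one, ring as in 13 | O=C(/C=C/[C@]1(C)C[C@H](C)[C@@H](CC(=O)OC)OO1)N1C(=O)OC[C@H]1Cc1ccccc1
F2 | step 13 | saturated imide: (4R)-4-benzyl-3-[3-(dioxanyl)propanoyl]-1,3-oxazolidin-2-one, ring as in 13 | O=C(CC[C@]1(C)C[C@H](C)[C@@H](CC(=O)OC)OO1)N1C(=O)OC[C@H]1Cc1ccccc1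
F3 | step 13 | ethyl (2E,4E)-2,4-dimethyl-6-phenylhexa-2,4-dienoate | CCOC(=O)/C(C)=C/C(C)=C/Cc1ccccc1
F4 | step 13 | (2E,4E)-2,4-dimethyl-6-phenylhexa-2,4-dien-1-ol | OC/C(C)=C/C(C)=C/Cc1ccccc1
F5 | step 13 | [(2E,4E)-6-bromo-3,5-dimethylhexa-2,4-dien-1-yl]benzene | BrC/C(C)=C/C(C)=C/Cc1ccccc1
F6 | step 13 | 8R alkylated imide: (4R)-4-benzyl-oxazolidinone imide of acid 25 | CC(=C\Cc1ccccc1)/C=C(\C)C[C@@H](C(=O)N1C(=O)OC[C@H]1Cc1ccccc1)C[C@]1(C)C[C@H](C)[C@@H](CC(=O)OC)OO1
F7 | step 5 | methyl (2S)-4-(hydroxymethyl)-2-methylpent-4-enoate | COC(=O)[C@@H](C)CC(=C)CO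
F8 | step 5 | methyl (2E,4S)-6-(hydroxymethyl)-4-methylhepta-2,6-dienoate | COC(=O)/C=C/[C@@H](C)CC(=C)CO
F9 | step 5 | methyl (2E,4S)-7-hydroxy-4,6-dimethyl-6-(triethylsilylperoxy)hept-2-enoate, both C6 epimers | COC(=O)/C=C/[C@@H](C)CC(C)(CO)OO[Si](CC)(CC)CC
F10 | step 5 | methyl 2-[(3R,4S,6S)-6-(hydroxymethyl)-4,6-dimethyl-1,2-dioxan-3-yl]acetate | OC[C@]1(C)C[C@H](C)[C@@H](CC(=O)OC)OO1
F11 | step 16 | C8' aldehyde corresponding to alcohol 27 | CC(=C\Cc1ccccc1)/C=C(\C)C[C@@H](C=O)C[C@]1(C)C[C@H](C)[C@@H](CC(=O)OC)OO1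
F12 | step 16 | tosylhydrazone of F11 | CC(=C\Cc1ccccc1)/C=C(\C)C[C@@H](C=NNS(=O)(=O)c1ccc(C)cc1)C[C@]1(C)C[C@H](C)[C@@H](CC(=O)OC)OO1
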